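**Stereochemical reading of the target.** The SMILES gives (1R,4aS,8aS): H‑5 α, angular CH3 β, and the arylmethyl carbon C11 on the α face of C9, trans to the angular methyl. This is the 9‑epi arrangement relative to drimenol, so the route must put H‑9 on the β face. The route is designed on paper; conditions are precedent-based and untested.

## Retrosynthetic overview

1. Aryl O‑sulfate ⇐ free phenol; CHO ⇐ magnesium‑mediated ortho‑formylation of that phenol; the catechol is carried as a bis‑allyl ether and the oxygen to be sulfated as a MOM ether.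
2. C9–H (β) and the C7=C8 alkene ⇐ 1,3‑reductive transposition of a Δ8‑7‑one (tosylhydrazone → allylic diazene → retro‑ene).
3. Δ8‑7‑one ⇐ oxidative 1,3‑transposition of a tertiary allylic alcohol ⇐ benzylic Grignard + 11‑nordrim‑7‑en‑9‑one (C9–C11 bond).
4. That enone ⇐ (−)‑sclareol by side‑chain degradation; the arene ⇐ 2,4,5‑trihydroxybenzaldehyde.
5. No ring is formed: rings A and B (trans‑decalin, C5 and C10) come intact from sclareol and the benzene ring from the aldehyde.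

Assumption: the target is made as drawn, as the free aryl hydrogen sulfate; sulfate‑bearing compounds are written in this neutral form.

Notation: drimane numbering (C9 bears C11, C10 bears the angular methyl, α = face opposite the angular methyl). Ar = 2‑(methoxymethoxy)‑4,5‑bis(allyloxy)phenyl. "9‑epi‑drim‑7‑en‑11‑yl" = [(1R,4aS,8aS)‑2,5,5,8a‑tetramethyl‑1,4,4a,5,6,7,8,8a‑octahydronaphthalen‑1‑yl]methyl (C11 α, H‑9 β).

## Route

Step 1
Reactants: 1 (−)‑sclareol
Product: 4 8α‑hydroxy‑14,15‑dinorlabdan‑13‑one, via labdane tetrol 2 (not isolated), via hydroxy aldehyde 3 (not isolated)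
Conditions: OsO4 (2 mol %), NaIO4 (3.5 equiv), THF–H2O, rt
Reagents that add atoms: none
Why: Lemieux–Johnson oxidation, in which dihydroxylation of the vinyl group and periodate cleavage of the 13,14,15‑triol unit (C15 as formaldehyde, C14 as formic acid) unmask the methyl ketone without touching a stereocentre.

Step 2
Reactants: 4 8α‑hydroxy‑14,15‑dinorlabdan‑13‑one
Product: 5 drim‑9(11)‑en‑8α‑ol
Conditions: hν (medium‑pressure Hg lamp, quartz), hexane, rt, N2
Reagents that add atoms: none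
Why: Norrish type 2 fragmentation, in which the excited ketone abstracts the γ‑hydrogen at C9 and the 1,4‑biradical cleaves C11–C12, expelling acetone (as its enol) and leaving the exocyclic C9=C11 alkene with C5, C8 and C10 untouched.

Step 3
Reactants: 5 drim‑9(11)‑en‑8α‑ol
Product: 7 8α‑hydroxy‑11‑nordriman‑9‑one, via secondary ozonide 6 (not isolated)
Conditions: O3, CH2Cl2, −78 °C; then Me2S, −78 °C → rt
Reagents that add atoms: ozone, [O-][O+]=O
Why: Ozonolysis (Criegee mechanism) of the 1,1‑disubstituted alkene with reductive work‑up excises C11 as formaldehyde and leaves the C9 ketone.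

Step 4
Reactants: 7 8α‑hydroxy‑11‑nordriman‑9‑one
Product: 9 11‑nordrim‑7‑en‑9‑one, via exocyclic enone 8 (not isolated)
Conditions: SOCl2, pyridine, CH2Cl2, −78 → 0 °C; then RhCl3·3H2O (5 mol %), EtOH, 80 °C
Reagents that add atoms: none
Why: E2 dehydration of the tertiary α‑ketol (the equatorial 8α‑oxygen is antiperiplanar only to methyl hydrogens, so the exocyclic enone forms first) followed by rhodium‑catalysed migration of the double bond into the ring gives the more stable 2‑methyl enone.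

Step 5
Reactants: 10 2,4,5‑trihydroxybenzaldehyde
Product: 11 2‑hydroxy‑4,5‑bis(allyloxy)benzaldehyde
Conditions: allyl bromide (2.1 equiv), Li2CO3, DMF, 45 °C
Reagents that add atoms: allyl bromide, C=CCBr
Why: Williamson etherification, in which the 2‑OH is held in the lithium chelate with the aldehyde so only the 4‑ and 5‑phenoxides are alkylated.

Step 6
Reactants: 11 2‑hydroxy‑4,5‑bis(allyloxy)benzaldehyde
Product: 12 2‑(methoxymethoxy)‑4,5‑bis(allyloxy)benzaldehyde
Conditions: MOMCl, i‑Pr2NEt, DMAP (cat.), CH2Cl2, 0 → 40 °C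
Reagents that add atoms: chloromethyl methyl ether, COCCl
Why: O‑alkylation of the remaining phenol to the MOM acetal gives a group that is orthogonal to the allyl ethers and stable to the organomagnesium step.

Step 7
Reactants: 12 2‑(methoxymethoxy)‑4,5‑bis(allyloxy)benzaldehyde
Product: 13 [2‑(methoxymethoxy)‑4,5‑bis(allyloxy)phenyl]methanol
Conditions: NaBH4, MeOH, 0 °C
Reagents that add atoms: none
Why: Borohydride reduction of the aldehyde, whose carbon becomes C11 of the target.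

Step 8
Reactants: 13 [2‑(methoxymethoxy)‑4,5‑bis(allyloxy)phenyl]methanol
Product: 15 1‑(chloromethyl)‑2‑(methoxymethoxy)‑4,5‑bis(allyloxy)benzene, via benzylic mesylate 14 (not isolated)
Conditions: MsCl, Et3N, CH2Cl2, 0 °C; then LiCl, THF, rt; used crude
Reagents that add atoms: lithium chloride, [Li+].[Cl-]
Why: Mesylation and in situ SN2 displacement by chloride under non‑acidic conditions that keep the MOM acetal.

Step 9
Reactants: 9 11‑nordrim‑7‑en‑9‑one; 15 1‑(chloromethyl)‑2‑(methoxymethoxy)‑4,5‑bis(allyloxy)benzene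
Product: 17 11‑Ar‑drim‑7‑en‑9β‑ol (C11 α), via benzylmagnesium chloride 16 (not isolated)
Conditions: 15 (1.8 equiv), Mg turnings, 2‑MeTHF, 0 °C, slow addition; then 9, THF, −78 → 0 °C; aq NH4Cl
Reagents that add atoms: none
Why: Grignard 1,2‑addition to the non‑enolisable enone forms the C9–C11 bond, with attack anti to the angular methyl (α face) setting a carbinol centre that is erased again in step 10.

Step 10
Reactants: 17 11‑Ar‑drim‑7‑en‑9β‑ol
Product: 18 11‑Ar‑drim‑8‑en‑7‑one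
Conditions: PCC (3 equiv), 4 Å MS, CH2Cl2, rt
Reagents that add atoms: pyridinium chlorochromate, [O-][Cr](=O)(=O)Cl.c1cc[nH+]cc1
Why: Babler–Dauben oxidative 1,3‑transposition, in which the tertiary allylic chromate ester shifts to C7 and is oxidised to the transposed tetrasubstituted enone.

Step 11
Reactants: 18 11‑Ar‑drim‑8‑en‑7‑one
Product: 19 11‑Ar‑drim‑8‑en‑7‑one N‑tosylhydrazone
Conditions: TsNHNH2 (1.3 equiv), PPTS (cat.), EtOH, 60 °C
Reagents that add atoms: 4‑methylbenzenesulfonohydrazide, Cc1ccc(cc1)S(=O)(=O)NN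
Why: Condensation of the unhindered C7 carbonyl to the tosylhydrazone prepares the reductive transposition.

Step 12
Reactants: 19 11‑Ar‑drim‑8‑en‑7‑one N‑tosylhydrazone
Product: 21 1‑(9‑epi‑drim‑7‑en‑11‑yl)‑2‑(methoxymethoxy)‑4,5‑bis(allyloxy)benzene, via allylic diazene 20 (not isolated)
Conditions: catecholborane (3 equiv), CHCl3, 0 °C → rt; then NaOAc·3H2O, 60 °C
Reagents that add atoms: none
Why: Kabalka reduction with 1,3‑reductive transposition, in which hydride adds to C=N from the less hindered α face, loss of sulfinate gives the 7β‑diazene, and its suprafacial retro‑ene loss of N2 places hydrogen on the β face of C9 and the alkene at C7=C8 (C11 α, 1R), the same course by which cholest‑4‑en‑3‑one tosylhydrazone gives 5β‑cholest‑3‑ene.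

Step 13
Reactants: 21 1‑(9‑epi‑drim‑7‑en‑11‑yl)‑2‑(methoxymethoxy)‑4,5‑bis(allyloxy)benzene
Product: 22 2‑(9‑epi‑drim‑7‑en‑11‑yl)‑4,5‑bis(allyloxy)phenol
Conditions: ZnBr2 (1 equiv), n‑PrSH (2 equiv), CH2Cl2, 0 °C, 15 min
Reagents that add atoms: none
Why: Lewis acid–thiol cleavage of the aryl MOM acetal under non‑protic conditions spares the allyl ethers and avoids acid cyclisation of the phenol onto the C7=C8 alkene.

Step 14
Reactants: 22 2‑(9‑epi‑drim‑7‑en‑11‑yl)‑4,5‑bis(allyloxy)phenol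
Product: 24 2‑hydroxy‑5,6‑bis(allyloxy)‑3‑(9‑epi‑drim‑7‑en‑11‑yl)benzaldehyde, via salicyl alcohol 23 (not isolated)
Conditions: MgCl2 (3 equiv), Et3N (6 equiv), (CH2O)n (10 equiv), MeCN, 80 °C
Reagents that add atoms: formaldehyde (as paraformaldehyde), C=O
Why: Casnati–Skattebøl ortho‑formylation, in which the magnesium phenoxide delivers formaldehyde to the only free ortho position and a second formaldehyde oxidises the resulting salicyl alcohol by hydride transfer.

Step 15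
Reactants: 24 2‑hydroxy‑5,6‑bis(allyloxy)‑3‑(9‑epi‑drim‑7‑en‑11‑yl)benzaldehyde
Product: 25 2‑formyl‑3,4‑bis(allyloxy)‑6‑(9‑epi‑drim‑7‑en‑11‑yl)phenyl hydrogen sulfate
Conditions: SO3·pyridine (6 equiv), pyridine, 45 °C
Reagents that add atoms: sulfur trioxide–pyridine complex, [O-]S(=O)(=O)[n+]1ccccc1
Why: O‑sulfation (sulfuryl transfer) of the only free hydroxyl, the one ortho to both the formyl group and the terpenylmethyl group.

Step 16
Reactants: 25 2‑formyl‑3,4‑bis(allyloxy)‑6‑(9‑epi‑drim‑7‑en‑11‑yl)phenyl hydrogen sulfate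
Product: 26 2‑formyl‑3,4‑dihydroxy‑6‑{[(1R,4aS,8aS)‑2,5,5,8a‑tetramethyl‑1,4,4a,5,6,7,8,8a‑octahydronaphthalen‑1‑yl]methyl}phenyl hydrogen sulfate
Conditions: Pd(PPh3)4 (10 mol %), p‑TolSO2H (3 equiv), THF–MeOH, rt, Ar; then Dowex 50WX8 (H+ form), MeOH–H2O, 0 °C, lyophilise
Reagents that add atoms: none
Why: Tsuji–Trost deallylation, in which zerovalent palladium ionises both aryl allyl ethers to π‑allyl complexes that are trapped by the sulfinic acid, leaving aldehyde, alkene and sulfate intact, and cation exchange gives the free hydrogen sulfate.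

## Compound list

1 | (−)‑sclareol, (13R)‑labd‑14‑ene‑8α,13‑diol | C[C@@]1(O)CC[C@H]2C(C)(C)CCC[C@]2(C)[C@H]1CC[C@@](C)(O)C=C | starting material
2 | (13R)‑labdane‑8α,13,14,15‑tetrol (C14 epimers) | C[C@@]1(O)CC[C@H]2C(C)(C)CCC[C@]2(C)[C@H]1CC[C@@](C)(O)C(O)CO | intermediate (not isolated)
3 | (13R)‑8α,13‑dihydroxy‑15‑norlabdan‑14‑al | C[C@@]1(O)CC[C@H]2C(C)(C)CCC[C@]2(C)[C@H]1CC[C@@](C)(O)C=O | intermediate (not isolated)
4 | 8α‑hydroxy‑14,15‑dinorlabdan‑13‑one | C[C@@]1(O)CC[C@H]2C(C)(C)CCC[C@]2(C)[C@H]1CCC(C)=O | intermediate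
5 | drim‑9(11)‑en‑8α‑ol | C[C@@]1(O)CC[C@H]2C(C)(C)CCC[C@]2(C)C1=C | intermediate
6 | secondary ozonide of 5 (spiro‑1,2,4‑trioxolane at C9, C9 epimers) | C[C@@]1(O)CC[C@H]2C(C)(C)CCC[C@]2(C)C13OCOO3 | intermediate (not isolated)
7 | 8α‑hydroxy‑11‑nordriman‑9‑one | C[C@@]1(O)CC[C@H]2C(C)(C)CCC[C@]2(C)C1=O | intermediate
8 | 11‑nordrim‑8(12)‑en‑9‑one | C=C1CC[C@H]2C(C)(C)CCC[C@]2(C)C1=O | intermediate (not isolated)
9 | 11‑nordrim‑7‑en‑9‑one, (4aS,8aS)‑2,5,5,8a‑tetramethyl‑4a,5,6,7,8,8a‑hexahydronaphthalen‑1(4H)‑one | CC1=CC[C@H]2C(C)(C)CCC[C@]2(C)C1=O | intermediate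
10 | 2,4,5‑trihydroxybenzaldehyde | O=Cc1cc(O)c(O)cc1O | starting material
11 | 2‑hydroxy‑4,5‑bis(allyloxy)benzaldehyde | O=Cc1cc(OCC=C)c(OCC=C)cc1O | intermediate
12 | 2‑(methoxymethoxy)‑4,5‑bis(allyloxy)benzaldehyde | O=Cc1cc(OCC=C)c(OCC=C)cc1OCOC | intermediate
13 | [2‑(methoxymethoxy)‑4,5‑bis(allyloxy)phenyl]methanol | OCc1cc(OCC=C)c(OCC=C)cc1OCOC | intermediate
14 | [2‑(methoxymethoxy)‑4,5‑bis(allyloxy)phenyl]methyl methanesulfonate | CS(=O)(=O)OCc1cc(OCC=C)c(OCC=C)cc1OCOC | intermediate (not isolated)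
15 | 1‑(chloromethyl)‑2‑(methoxymethoxy)‑4,5‑bis(allyloxy)benzene | ClCc1cc(OCC=C)c(OCC=C)cc1OCOC | intermediate
16 | [2‑(methoxymethoxy)‑4,5‑bis(allyloxy)phenyl]methylmagnesium chloride | Cl[Mg]Cc1cc(OCC=C)c(OCC=C)cc1OCOC | intermediate (not isolated)
17 | 11‑Ar‑drim‑7‑en‑9β‑ol (9β‑OH, C11 α) | CC1=CC[C@H]2C(C)(C)CCC[C@]2(C)[C@]1(O)Cc1cc(OCC=C)c(OCC=C)cc1OCOC | intermediate
18 | 11‑Ar‑drim‑8‑en‑7‑one | O=C1C[C@H]2C(C)(C)CCC[C@]2(C)C(Cc3cc(OCC=C)c(OCC=C)cc3OCOC)=C1C | intermediate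
19 | 11‑Ar‑drim‑8‑en‑7‑one N‑tosylhydrazone (C=N geometry not defined) | Cc1ccc(cc1)S(=O)(=O)NN=C1C[C@H]2C(C)(C)CCC[C@]2(C)C(Cc3cc(OCC=C)c(OCC=C)cc3OCOC)=C1C | intermediate
20 | 7β‑diazenyl‑11‑Ar‑drim‑8‑ene | N=N[C@H]1C[C@H]2C(C)(C)CCC[C@]2(C)C(Cc3cc(OCC=C)c(OCC=C)cc3OCOC)=C1C | intermediate (not isolated)
21 | 1‑(9‑epi‑drim‑7‑en‑11‑yl)‑2‑(methoxymethoxy)‑4,5‑bis(allyloxy)benzene | CC1=CC[C@H]2C(C)(C)CCC[C@]2(C)[C@@H]1Cc1cc(OCC=C)c(OCC=C)cc1OCOC | intermediate
22 | 2‑(9‑epi‑drim‑7‑en‑11‑yl)‑4,5‑bis(allyloxy)phenol | CC1=CC[C@H]2C(C)(C)CCC[C@]2(C)[C@@H]1Cc1cc(OCC=C)c(OCC=C)cc1O | intermediate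
23 | 2‑(9‑epi‑drim‑7‑en‑11‑yl)‑4,5‑bis(allyloxy)‑6‑(hydroxymethyl)phenol | CC1=CC[C@H]2C(C)(C)CCC[C@]2(C)[C@@H]1Cc1cc(OCC=C)c(OCC=C)c(CO)c1O | intermediate (not isolated)
24 | 2‑hydroxy‑5,6‑bis(allyloxy)‑3‑(9‑epi‑drim‑7‑en‑11‑yl)benzaldehyde | CC1=CC[C@H]2C(C)(C)CCC[C@]2(C)[C@@H]1Cc1cc(OCC=C)c(OCC=C)c(C=O)c1O | intermediate
25 | 2‑formyl‑3,4‑bis(allyloxy)‑6‑(9‑epi‑drim‑7‑en‑11‑yl)phenyl hydrogen sulfate | CC1=CC[C@H]2C(C)(C)CCC[C@]2(C)[C@@H]1Cc1cc(OCC=C)c(OCC=C)c(C=O)c1OS(=O)(=O)O | intermediate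
26 | 2‑formyl‑3,4‑dihydroxy‑6‑{[(1R,4aS,8aS)‑2,5,5,8a‑tetramethyl‑1,4,4a,5,6,7,8,8a‑octahydronaphthalen‑1‑yl]methyl}phenyl hydrogen sulfate | CC1=CC[C@H]2C(C)(C)CCC[C@]2(C)[C@@H]1Cc1cc(O)c(O)c(C=O)c1OS(=O)(=O)O | target

## Step count and risks

Total step count: 16. Longest linear sequence: 12 steps (1–4 then 9–16 from sclareol; the arene branch 5–8 then 9–16 is equally long).

Three steps most likely to fail:

**Step 9.** The benzylic Grignard reagent 16 is prone to Wurtz coupling, and the carbonyl of 9 is flanked by a quaternary carbon, so 1,4‑addition or poor conversion is possible. The fallback replaces carbonyl addition plus two transpositions by a directed allylic substitution that sets C9 directly. It sets out from 9 (and uses 16 made from 15) and comes back at 21, bypassing 17–20. Nucleophilic epoxidation of 9 (H2O2, NaOH, MeOH, 0 °C) from the α face gives 7α,8α‑epoxy‑11‑nordriman‑9‑one F1. Wharton transposition (N2H4·H2O, AcOH cat., MeOH) gives 11‑nordrim‑8‑en‑7α‑ol F2. PhNCO and Et3N give 11‑nordrim‑8‑en‑7α‑yl N‑phenylcarbamate F3. Deprotonation (MeLi, −78 °C), CuI and then 16 deliver the benzyl group from the carbamate face (syn‑SN2′, α face of C9) while the alkene moves to C7=C8, which is 21.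

**Step 12.** The C9 configuration depends on α‑face hydride addition to the hydrazone and on the 7β‑diazene reaching the β face of C9 in a conformationally locked ring B; the 9β‑arylmethyl epimer or the Δ8 isomer would be the failure. The fallback delivers the hydrogen from a palladium hydride instead of a diazene. It sets out from 18 and comes back at 21. Luche reduction (NaBH4, CeCl3·7H2O, MeOH, 0 °C; axial hydride attack) gives 11‑Ar‑drim‑8‑en‑7β‑ol F4. Mitsunobu inversion with formic acid (PPh3, DIAD, THF) gives 11‑Ar‑drim‑8‑en‑7α‑yl formate F5. With Pd(OAc)2 and n‑Bu3P in dioxane (rt → 60 °C), zerovalent palladium ionises the formate with inversion (metal on the β face), loss of CO2 gives a palladium hydride, and reductive elimination puts hydride on the β face of the more substituted allyl terminus C9, giving 21 (Tsuji–Mandai formate hydrogenolysis).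

**Step 14.** The only free ortho position lies between the phenol and an allyloxy group, so the magnesium‑mediated formylation may stall. The fallback is a boron‑templated ortho‑hydroxymethylation followed by a separate oxidation. It sets out from 22 and comes back at 24, passing through 23 (then isolated). PhB(OH)2, (CH2O)n and EtCO2H (cat.) in toluene at reflux (Dean–Stark) give the 2‑phenyl‑4H‑1,3,2‑benzodioxaborin of 23 F6. Exchange with pinacol releases 23, and MnO2 in CH2Cl2 oxidises the benzylic alcohol to 24.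

## Further compounds

F1 | step 9 | 7α,8α‑epoxy‑11‑nordriman‑9‑one | C[C@@]12O[C@@H]1C[C@H]3C(C)(C)CCC[C@]3(C)C2=O
F2 | step 9 | 11‑nordrim‑8‑en‑7α‑ol | O[C@@H]1C[C@H]2C(C)(C)CCC[C@]2(C)C=C1C
F3 | step 9 | 11‑nordrim‑8‑en‑7α‑yl N‑phenylcarbamate | O=C(Nc1ccccc1)O[C@@H]1C[C@H]2C(C)(C)CCC[C@]2(C)C=C1C
F4 | step 12 | 11‑Ar‑drim‑8‑en‑7β‑ol | O[C@H]1C[C@H]2C(C)(C)CCC[C@]2(C)C(Cc3cc(OCC=C)c(OCC=C)cc3OCOC)=C1C
F5 | step 12 | 11‑Ar‑drim‑8‑en‑7α‑yl formate | O=CO[C@@H]1C[C@H]2C(C)(C)CCC[C@]2(C)C(Cc3cc(OCC=C)c(OCC=C)cc3OCOC)=C1C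
F6 | step 14 | 2‑phenyl‑4H‑1,3,2‑benzodioxaborin of 23 (6,7‑bis(allyloxy)‑8‑(9‑epi‑drim‑7‑en‑11‑yl)) | CC1=CC[C@H]2C(C)(C)CCC[C@]2(C)[C@@H]1Cc1cc(OCC=C)c(OCC=C)c2COB(c3ccccc3)Oc12
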